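**Retrosynthetic overview** (germacrane numbering: ring carbons C1–C10, C11 the methylene-bearing carbon, C12 the lactone carbonyl, C13 the =CH2, C14 and C15 the methyls on C10 and C4; ring A = ten-membered carbocycle, ring B = γ-lactone, ring C = oxirane)
1. The strategy rests on the C9–C10 bond of ring A: C9 is a ring CH2 joined to the methyl-bearing sp2 carbon C10 of the E-C1=C10 alkene (the later oxirane), so it can be made by sp3–sp2 cross-coupling with the alkene geometry fixed beforehand.
2. Endgame after ring closure: PMB off O8, isovalerate on, epoxidation of C1=C10 (ring C), desilylation, oxidative lactonisation of the C6,C12-diol (ring B).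
3. Ring A: Negishi closure of the C9 alkylzinc onto the E-alkenyl iodide at C10 (33 to 35).
4. Open chain: C6–C7 by Evans syn-aldol (imide 19 + Z-enal 11); C9 added as PMBOCH2Li to a Weinreb amide; C8 by 1,3-anti reduction; PMB moved from O9 to O8 through a PMP acetal; E-alkenyl iodide by hydrozirconation–iodination of the 2-alkyne.
5. West fragment from propargyl alcohol (anti-carbomagnesiation/iodination, asymmetric propargylation, methyl capping, formylation). Ring order: A (step 21), C (step 24), B (step 26).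

Key step: step 21

Assumption: (R)-3,3'-bis(2,4,6-triisopropylphenyl)-1,1'-binaphthyl-2,2'-diyl hydrogen phosphate is taken to direct allenylboration to the Re face of enal 4, as with aryl and alkenyl aldehydes; the configuration at C3 would be checked on 6 (Mosher esters) and the (S)-acid used if the sense were opposite.

**Step 1**
Reactants: 1 prop-2-yn-1-ol
Product: 3 (Z)-3-iodo-2-methylprop-2-en-1-ol, via cyclic alkenylmagnesium alkoxide 2 (not isolated)
Conditions: MeMgBr (2.5 equiv), CuI (10 mol %), Et2O, -10 °C to reflux; then I2, THF, -20 to 0 °C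
Reagents that add atoms: methylmagnesium bromide C[Mg]Br; iodine II
Why: Copper-catalysed anti-carbomagnesiation of the propargylic alkoxide should place methyl on C4 and magnesium on C5 in a five-membered chelate, and iodinolysis with retention gives the Z-iodoalkene carrying C3, C4, C5 and C15.

**Step 2**
Reactants: 3 (Z)-3-iodo-2-methylprop-2-en-1-ol
Product: 4 (Z)-3-iodo-2-methylprop-2-enal
Conditions: MnO2 (activated, excess), CH2Cl2, 23 °C, dark; filtered solution used at once
Reagents that add atoms: none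
Why: Neutral heterogeneous allylic oxidation should give the sensitive β-iodoenal without Z to E isomerisation.

**Step 3**
Reactants: 4 (Z)-3-iodo-2-methylprop-2-enal; 5 allenylboronic acid pinacol ester
Product: 6 (3R,1Z)-1-iodo-2-methylhex-1-en-5-yn-3-ol
Conditions: (R)-3,3'-bis(2,4,6-triisopropylphenyl)-1,1'-binaphthyl-2,2'-diyl hydrogen phosphate (5 mol %), 4 Å molecular sieves, toluene, -20 °C; aqueous work-up
Reagents that add atoms: none
Why: Chiral phosphoric acid-catalysed allenylboration (SE2' through a six-membered chair transition state) should give the homopropargylic alcohol, the catalyst setting C3 (R) by Re-face addition.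

**Step 4**
Reactants: 6 (3R,1Z)-1-iodo-2-methylhex-1-en-5-yn-3-ol
Product: 7 tert-butyl{[(3R,1Z)-1-iodo-2-methylhex-1-en-5-yn-3-yl]oxy}dimethylsilane
Conditions: TBSCl, imidazole, DMF, 23 °C
Reagents that add atoms: tert-butyldimethylsilyl chloride CC(C)(C)[Si](C)(C)Cl
Why: Standard silylation of a secondary alcohol; C3 is untouched.

**Step 5**
Reactants: 7 tert-butyl{[(3R,1Z)-1-iodo-2-methylhex-1-en-5-yn-3-yl]oxy}dimethylsilane
Product: 9 tert-butyl{[(3R,1Z)-1-iodo-2-methylhept-1-en-5-yn-3-yl]oxy}dimethylsilane, via lithium acetylide 8 (not isolated)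
Conditions: LiHMDS (1.2 equiv), THF, -78 °C; then MeOTf, -78 to -20 °C
Reagents that add atoms: methyl trifluoromethanesulfonate COS(=O)(=O)C(F)(F)F
Why: Deprotonation of the terminal alkyne with an amide base (which spares the alkenyl iodide) and C-methylation of the acetylide installs C14 and gives the 2-alkyne.

**Step 6**
Reactants: 9 tert-butyl{[(3R,1Z)-1-iodo-2-methylhept-1-en-5-yn-3-yl]oxy}dimethylsilane
Product: 11 (2Z,4R)-4-[(tert-butyldimethylsilyl)oxy]-3-methyloct-2-en-6-ynal, via Z-alkenyllithium 10 (not isolated)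
Conditions: t-BuLi (2.1 equiv), Et2O, -78 °C, 20 min; then DMF, -78 to -40 °C; aq. NH4Cl
Reagents that add atoms: N,N-dimethylformamide CN(C)C=O
Why: Iodine–lithium exchange with retention and formylation should give the Z-enal (C6 aldehyde); keeping the alkenyllithium at -78 °C in ether avoids 1,4-silyl migration.

**Step 7**
Reactants: 12 2-methylenepropane-1,3-diol
Product: 13 2-{[(tert-butyldimethylsilyl)oxy]methyl}prop-2-en-1-ol
Conditions: NaH (1.0 equiv), THF, 0 °C; then TBSCl (1.0 equiv), 0 to 23 °C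
Reagents that add atoms: tert-butyldimethylsilyl chloride CC(C)(C)[Si](C)(C)Cl
Why: Monosilylation of the symmetrical diol through its poorly soluble monosodium alkoxide.

**Step 8**
Reactants: 13 2-{[(tert-butyldimethylsilyl)oxy]methyl}prop-2-en-1-ol
Product: 14 {[2-(bromomethyl)prop-2-en-1-yl]oxy}(tert-butyl)dimethylsilane
Conditions: CBr4, PPh3, CH2Cl2, 0 °C
Reagents that add atoms: carbon tetrabromide BrC(Br)(Br)Br
Why: Appel bromination of a primary allylic alcohol; the 2-substituted allyl unit is symmetrical, so allylic transposition is of no consequence.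

**Step 9**
Reactants: 14 {[2-(bromomethyl)prop-2-en-1-yl]oxy}(tert-butyl)dimethylsilane
Product: 16 3-{[(tert-butyldimethylsilyl)oxy]methyl}but-3-enoic acid, via allylmagnesium bromide 15 (not isolated)
Conditions: Mg turnings (excess), THF, 0 °C, slow addition; then CO2 (gas), -40 to 0 °C; cold 0.5 M HCl
Reagents that add atoms: carbon dioxide O=C=O
Why: Carboxylation of an allylic Grignard reagent gives the β,γ-unsaturated acid (C8 carboxyl, C7 methylene); slow addition to excess magnesium limits Wurtz coupling.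

**Step 10**
Reactants: 16 3-{[(tert-butyldimethylsilyl)oxy]methyl}but-3-enoic acid; 17 (S)-4-benzyl-1,3-oxazolidin-2-one
Product: 19 (4S)-4-benzyl-3-(3-{[(tert-butyldimethylsilyl)oxy]methyl}but-3-enoyl)-1,3-oxazolidin-2-one, via mixed pivalic anhydride 18 (not isolated)
Conditions: t-BuCOCl, Et3N, THF, -20 °C; then 17, LiCl, 23 °C
Reagents that add atoms: none
Why: N-acylation of the oxazolidinone through the mixed anhydride with LiCl activation avoids strong base and so conjugation of the β,γ-alkene.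

**Step 11**
Reactants: 19 (4S)-4-benzyl-3-(3-{[(tert-butyldimethylsilyl)oxy]methyl}but-3-enoyl)-1,3-oxazolidin-2-one; 11 (2Z,4R)-4-[(tert-butyldimethylsilyl)oxy]-3-methyloct-2-en-6-ynal
Product: 21 Evans syn-aldol adduct (3R,6R,7S; C8 imide), via dibutylboron Z-enolate 20 (not isolated)
Conditions: Bu2BOTf, Et3N, CH2Cl2, -78 to 0 °C; then 11, -78 to 0 °C; pH 7 buffer, MeOH, H2O2, 0 °C
Reagents that add atoms: none
Why: Evans syn-aldol reaction: the Z-boron enolate reacts through a Zimmerman–Traxler chair on the face opposite the benzyl group, forming C6–C7 and setting C6 (R) and C7 with the syn relation between O6 and C11.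

**Step 12**
Reactants: 21 Evans syn-aldol adduct
Product: 22 β-hydroxy Weinreb amide (3R,6R,7S)
Conditions: MeONHMe·HCl, AlMe3, CH2Cl2/THF, -20 to 0 °C; Rochelle salt work-up
Reagents that add atoms: N,O-dimethylhydroxylamine hydrochloride Cl.CNOC
Why: Aluminium amide transamination of the imide, assisted by the free C6 hydroxyl, releases the auxiliary and gives the Weinreb amide without touching C7.

**Step 13**
Reactants: 23 (tributylstannyl)methanol
Product: 24 tributyl{[(4-methoxybenzyl)oxy]methyl}stannane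
Conditions: NaH, THF/DMF, 0 °C; then 4-methoxybenzyl chloride, Bu4NI (cat.), 23 °C
Reagents that add atoms: 4-methoxybenzyl chloride COc1ccc(CCl)cc1
Why: Williamson etherification gives the α-alkoxymethylstannane, the precursor of the C9 nucleophile.

**Step 14**
Reactants: 22 β-hydroxy Weinreb amide; 24 tributyl{[(4-methoxybenzyl)oxy]methyl}stannane
Product: 26 β-hydroxy ketone (C8 ketone, C9–OPMB; 3R,6R,7S), via PMB-oxymethyllithium 25 (not isolated)
Conditions: 24 (3.3 equiv), n-BuLi (3.0 equiv), THF, -78 °C; then 22, -78 °C; aq. NH4Cl at -78 °C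
Reagents that add atoms: none
Why: Tin–lithium exchange gives the α-alkoxy organolithium, which adds once to the Weinreb amide (stable chelated tetrahedral intermediate) to install C9; one equivalent is spent on the C6 hydroxyl.

**Step 15**
Reactants: 26 β-hydroxy ketone
Product: 27 anti-1,3-diol (C6–OH, C8–OH, C9–OPMB; 3R,6R,7S,8S)
Conditions: Me4NBH(OAc)3, MeCN/AcOH (1:1), -35 °C
Reagents that add atoms: none
Why: Evans–Saksena reduction: the C6 alkoxy(diacetoxy)borohydride delivers hydride intramolecularly through a chair, setting C8 anti to O6.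

**Step 16**
Reactants: 27 anti-1,3-diol
Product: 28 C8,C9 p-methoxybenzylidene acetal (dioxolane; free C6–OH; acetal epimers)
Conditions: DDQ (1.2 equiv), 4 Å molecular sieves, CH2Cl2, 0 °C
Reagents that add atoms: none
Why: Anhydrous DDQ oxidation of the PMB ether gives an oxocarbenium ion that is trapped by the adjacent C8 hydroxyl (five-membered ring favoured over the seven-membered one through O6), which distinguishes O8 from O6.

**Step 17**
Reactants: 28 C8,C9 p-methoxybenzylidene acetal
Product: 29 C6 TBS ether of the acetal (3R,6R,7R,8S)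
Conditions: TBSOTf, 2,6-lutidine, CH2Cl2, -78 °C
Reagents that add atoms: tert-butyldimethylsilyl trifluoromethanesulfonate CC(C)(C)[Si](C)(C)OS(=O)(=O)C(F)(F)F
Why: Silylation of the hindered allylic C6 alcohol with the silyl triflate at low temperature, where the acetal is stable.

**Step 18**
Reactants: 29 C6 TBS ether of the acetal
Product: 31 E-alkenyl iodide (iodine on C10), via alkenylzirconocene chloride 30 (not isolated)
Conditions: Cp2Zr(H)Cl (2.5 equiv), THF, 23 to 45 °C; then I2, THF, 0 °C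
Reagents that add atoms: iodine II
Why: Syn-hydrozirconation of the 2-alkyne, equilibrated with excess Schwartz reagent to put zirconium on the less hindered methyl-bearing C10, followed by iodinolysis with retention should give the E-2-iodo-2-alkene; the 1,1-disubstituted and trisubstituted alkenes react more slowly.

**Step 19**
Reactants: 31 E-alkenyl iodide acetal
Product: 32 primary alcohol (C9–OH) with C8 PMB ether (3R,6R,7R,8S)
Conditions: DIBAL-H (4 equiv), CH2Cl2, -78 to 0 °C; Rochelle salt work-up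
Reagents that add atoms: none
Why: Reductive opening of the p-methoxybenzylidene acetal: aluminium binds the less hindered primary oxygen, so the PMB group ends on the secondary O8 and C9–OH is freed.

**Step 20**
Reactants: 32 primary alcohol
Product: 33 open-chain C9 alkyl iodide / C10 E-alkenyl iodide (3R,6R,7R,8S)
Conditions: I2, PPh3, imidazole, CH2Cl2, 0 to 23 °C
Reagents that add atoms: iodine II
Why: Appel-type iodination of the primary alcohol through the alkoxyphosphonium salt.

**Step 21**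
Reactants: 33 open-chain diiodide
Product: 35 (1(10)E,4Z)-cyclodecadiene with O8 PMB and O3, O6, O12 TBS (3R,6R,7R,8R), via alkylzinc iodide 34 (not isolated)
Conditions: Zn dust (activated with 1,2-dibromoethane and Me3SiCl), LiCl, THF, 25 °C; excess zinc removed; then syringe-pump addition over 12 h to Pd(P(t-Bu)3)2 (15 mol %, zerovalent palladium), THF/NMP (2:1), 40 °C, final concentration about 1 mM
Reagents that add atoms: none
Why: Proposed new method: LiCl-activated zinc should insert into the primary C9–I bond much faster than into the alkenyl C10–I bond to give alkylzinc iodide 34; zerovalent palladium then adds oxidatively to the E-alkenyl iodide with retention, intramolecular transmetallation gives an eleven-membered alkyl(alkenyl)palladacycle, and reductive elimination forms C9–C10. The closest known reaction types are the intermolecular alkylzinc–alkenyl halide Negishi coupling with this catalyst and sp3–sp2 Negishi or B-alkyl Suzuki–Miyaura macrocyclisations to larger rings; a ten-membered carbocycle has not been closed this way. Ring A is closed end to end by reductive elimination, with the Z-C4=C5 alkene and the branched C6–C8 segment pre-folding the chain. No stereocentre is formed, and both alkene geometries are fixed beforehand and retained. The step needs chemoselective zinc insertion (secured by the higher reactivity of the primary alkyl iodide), survival of the β-PMB-oxy alkylzinc (aprotic THF at 25 °C, by analogy with the stability of (1,3-dioxolan-2-ylmethyl)zinc bromide) and fast reductive elimination over β-hydride or β-alkoxide elimination (bulky P(t-Bu)3). Ring closure over oligomerisation is secured by slow addition at high dilution.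

**Step 22**
Reactants: 35 protected cyclodecadiene
Product: 36 C8 alcohol (3R,6R,7R,8R)
Conditions: DDQ, CH2Cl2/pH 7 phosphate buffer (10:1), 0 °C
Reagents that add atoms: none
Why: Oxidative cleavage of the PMB ether frees only O8; silyl ethers and the unconjugated alkenes are inert.

**Step 23**
Reactants: 36 C8 alcohol; 37 isovaleric acid
Product: 38 C8 isovalerate (3R,6R,7R,8R)
Conditions: EDC·HCl, 4-(dimethylamino)pyridine, CH2Cl2, 23 °C
Reagents that add atoms: none
Why: Steglich esterification of the secondary alcohol with retention at C8.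

**Step 24**
Reactants: 38 C8 isovalerate
Product: 39 1,10-epoxide (1R,3R,6R,7R,8R,10R)
Conditions: m-CPBA (1.1 equiv), NaHCO3, CH2Cl2, -20 to 0 °C
Reagents that add atoms: 3-chloroperoxybenzoic acid O=C(OO)c1cccc(Cl)c1
Why: Prilezhaev epoxidation of the most electron-rich alkene (C1=C10; C4=C5 is flanked by two silyloxy carbons and C11=C13 is 1,1-disubstituted); syn addition to the E-alkene from the exposed outer face of the ring conformer should set C1 and C10.

**Step 25**
Reactants: 39 1,10-epoxide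
Product: 40 triol (C3–OH, C6–OH, C12–OH; 1R,3R,6R,7S,8R,10R)
Conditions: HF·pyridine, excess pyridine, THF, 0 to 23 °C
Reagents that add atoms: none
Why: Buffered fluoride desilylation removes the three TBS groups under conditions mild enough for the ester and the trisubstituted oxirane.

**Step 26**
Reactants: 40 triol
Product: 43 target (CNP0300193.1), via C12 aldehyde 41 (not isolated), via lactol 42 (not isolated)
Conditions: 2,2,6,6-tetramethylpiperidin-1-oxyl (TEMPO, 20 mol %), PhI(OAc)2 (2.5 equiv), CH2Cl2, 23 °C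
Reagents that add atoms: none
Why: Oxoammonium oxidation is selective for the primary allylic C12 alcohol; the aldehyde closes onto O6 to the five-membered lactol, which is oxidised to the α-methylene-γ-lactone (ring B), C6 and C7 being unchanged.

**Compound list**
1 | prop-2-yn-1-ol (propargyl alcohol) | C#CCO | starting material
2 | cyclic (Z)-alkenylmagnesium alkoxide (4-methyl-2,5-dihydro-1,2-oxamagnesole) | CC1=C[Mg]OC1 | intermediate
3 | (Z)-3-iodo-2-methylprop-2-en-1-ol | OC/C(C)=C\I | intermediate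
4 | (Z)-3-iodo-2-methylprop-2-enal | O=C/C(C)=C\I | intermediate
5 | allenylboronic acid pinacol ester | C=C=CB1OC(C)(C)C(C)(C)O1 | starting material
6 | (3R,1Z)-1-iodo-2-methylhex-1-en-5-yn-3-ol | I/C=C(C)\[C@H](O)CC#C | intermediate
7 | tert-butyl{[(3R,1Z)-1-iodo-2-methylhex-1-en-5-yn-3-yl]oxy}dimethylsilane | I/C=C(C)\[C@H](O[Si](C)(C)C(C)(C)C)CC#C | intermediate
8 | lithium acetylide of 7 | I/C=C(C)\[C@H](O[Si](C)(C)C(C)(C)C)CC#C[Li] | intermediate
9 | tert-butyl{[(3R,1Z)-1-iodo-2-methylhept-1-en-5-yn-3-yl]oxy}dimethylsilane | I/C=C(C)\[C@H](O[Si](C)(C)C(C)(C)C)CC#CC | intermediate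
10 | (Z)-alkenyllithium from 9 | [Li]/C=C(C)\[C@H](O[Si](C)(C)C(C)(C)C)CC#CC | intermediate
11 | (2Z,4R)-4-[(tert-butyldimethylsilyl)oxy]-3-methyloct-2-en-6-ynal | O=C/C=C(C)\[C@H](O[Si](C)(C)C(C)(C)C)CC#CC | intermediate
12 | 2-methylenepropane-1,3-diol | C=C(CO)CO | starting material
13 | 2-{[(tert-butyldimethylsilyl)oxy]methyl}prop-2-en-1-ol | C=C(CO)CO[Si](C)(C)C(C)(C)C | intermediate
14 | {[2-(bromomethyl)prop-2-en-1-yl]oxy}(tert-butyl)dimethylsilane | C=C(CBr)CO[Si](C)(C)C(C)(C)C | intermediate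
15 | allylmagnesium bromide from 14 | C=C(C[Mg]Br)CO[Si](C)(C)C(C)(C)C | intermediate
16 | 3-{[(tert-butyldimethylsilyl)oxy]methyl}but-3-enoic acid | C=C(CC(=O)O)CO[Si](C)(C)C(C)(C)C | intermediate
17 | (S)-4-benzyl-1,3-oxazolidin-2-one | O=C1OC[C@H](Cc2ccccc2)N1 | starting material
18 | mixed pivalic anhydride of 16 | C=C(CC(=O)OC(=O)C(C)(C)C)CO[Si](C)(C)C(C)(C)C | intermediate
19 | (4S)-4-benzyl-3-(3-{[(tert-butyldimethylsilyl)oxy]methyl}but-3-enoyl)-1,3-oxazolidin-2-one | C=C(CO[Si](C)(C)C(C)(C)C)CC(=O)N1[C@@H](Cc2ccccc2)COC1=O | intermediate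
20 | dibutylboron Z-enolate of 19 | CCCCB(CCCC)O/C(=C\C(=C)CO[Si](C)(C)C(C)(C)C)N1[C@@H](Cc2ccccc2)COC1=O | intermediate
21 | Evans syn-aldol adduct, (4S)-4-benzyl-3-[(2S,3R,4Z,6R)-6-(TBS-oxy)-2-{3-(TBS-oxy)prop-1-en-2-yl}-3-hydroxy-5-methyldec-4-en-8-ynoyl]-1,3-oxazolidin-2-one | O=C(N1[C@@H](Cc2ccccc2)COC1=O)[C@@H](C(=C)CO[Si](C)(C)C(C)(C)C)[C@H](O)/C=C(C)\[C@H](O[Si](C)(C)C(C)(C)C)CC#CC | intermediate
22 | Weinreb amide, (2S,3R,4Z,6R)-6-(TBS-oxy)-2-{3-(TBS-oxy)prop-1-en-2-yl}-3-hydroxy-N-methoxy-N,5-dimethyldec-4-en-8-ynamide | CON(C)C(=O)[C@@H](C(=C)CO[Si](C)(C)C(C)(C)C)[C@H](O)/C=C(C)\[C@H](O[Si](C)(C)C(C)(C)C)CC#CC | intermediate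
23 | (tributylstannyl)methanol | CCCC[Sn](CCCC)(CCCC)CO | starting material
24 | tributyl{[(4-methoxybenzyl)oxy]methyl}stannane | CCCC[Sn](CCCC)(CCCC)COCc1ccc(OC)cc1 | intermediate
25 | [(4-methoxybenzyl)oxy]methyllithium | [Li]COCc1ccc(OC)cc1 | intermediate
26 | β-hydroxy ketone, (3S,4R,5Z,7R)-7-(TBS-oxy)-3-{3-(TBS-oxy)prop-1-en-2-yl}-4-hydroxy-1-[(4-methoxybenzyl)oxy]-6-methylundec-5-en-9-yn-2-one | COc1ccc(COCC(=O)[C@@H](C(=C)CO[Si](C)(C)C(C)(C)C)[C@H](O)/C=C(C)\[C@H](O[Si](C)(C)C(C)(C)C)CC#CC)cc1 | intermediate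
27 | anti-diol, (2S,3S,4R,5Z,7R)-7-(TBS-oxy)-3-{3-(TBS-oxy)prop-1-en-2-yl}-1-[(4-methoxybenzyl)oxy]-6-methylundec-5-en-9-yne-2,4-diol | COc1ccc(COC[C@@H](O)[C@@H](C(=C)CO[Si](C)(C)C(C)(C)C)[C@H](O)/C=C(C)\[C@H](O[Si](C)(C)C(C)(C)C)CC#CC)cc1 | intermediate
28 | C8,C9 p-methoxybenzylidene acetal of 27 (2-(4-methoxyphenyl)-1,3-dioxolane, free C6–OH, acetal epimers) | COc1ccc(cc1)C1OC[C@@H](O1)[C@@H](C(=C)CO[Si](C)(C)C(C)(C)C)[C@H](O)/C=C(C)\[C@H](O[Si](C)(C)C(C)(C)C)CC#CC | intermediate
29 | C6 TBS ether of 28 | COc1ccc(cc1)C1OC[C@@H](O1)[C@@H](C(=C)CO[Si](C)(C)C(C)(C)C)[C@H](O[Si](C)(C)C(C)(C)C)/C=C(C)\[C@H](O[Si](C)(C)C(C)(C)C)CC#CC | intermediate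
30 | (E)-alkenylzirconocene chloride from 29 (Zr on C10) | COc1ccc(cc1)C1OC[C@@H](O1)[C@@H](C(=C)CO[Si](C)(C)C(C)(C)C)[C@H](O[Si](C)(C)C(C)(C)C)/C=C(C)\[C@H](O[Si](C)(C)C(C)(C)C)C/C=C(C)/[Zr](Cl)(C1C=CC=C1)C1C=CC=C1 | intermediate
31 | (E)-C10 alkenyl iodide with C8,C9 acetal | COc1ccc(cc1)C1OC[C@@H](O1)[C@@H](C(=C)CO[Si](C)(C)C(C)(C)C)[C@H](O[Si](C)(C)C(C)(C)C)/C=C(C)\[C@H](O[Si](C)(C)C(C)(C)C)C/C=C(C)/I | intermediate
32 | primary C9 alcohol with C8 PMB ether and C10 E-alkenyl iodide (3R,6R,7R,8S) | OC[C@@H](OCc1ccc(OC)cc1)[C@@H](C(=C)CO[Si](C)(C)C(C)(C)C)[C@H](O[Si](C)(C)C(C)(C)C)/C=C(C)\[C@H](O[Si](C)(C)C(C)(C)C)C/C=C(C)/I | intermediate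
33 | open-chain C9 alkyl iodide / C10 E-alkenyl iodide, Z-C4=C5, O8 PMB, O3, O6, O12 TBS (3R,6R,7R,8S) | IC[C@@H](OCc1ccc(OC)cc1)[C@@H](C(=C)CO[Si](C)(C)C(C)(C)C)[C@H](O[Si](C)(C)C(C)(C)C)/C=C(C)\[C@H](O[Si](C)(C)C(C)(C)C)C/C=C(C)/I | intermediate
34 | C9 alkylzinc iodide from 33 | I[Zn]C[C@@H](OCc1ccc(OC)cc1)[C@@H](C(=C)CO[Si](C)(C)C(C)(C)C)[C@H](O[Si](C)(C)C(C)(C)C)/C=C(C)\[C@H](O[Si](C)(C)C(C)(C)C)C/C=C(C)/I | intermediate
35 | (1(10)E,4Z)-cyclodecadiene, O8 PMB, O3, O6, O12 TBS (3R,6R,7R,8R) | C1/C=C(C)/C[C@@H](OCc2ccc(OC)cc2)[C@@H](C(=C)CO[Si](C)(C)C(C)(C)C)[C@H](O[Si](C)(C)C(C)(C)C)/C=C(C)\[C@@H]1O[Si](C)(C)C(C)(C)C | intermediate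
36 | C8 alcohol of the cyclodecadiene (3R,6R,7R,8R) | C1/C=C(C)/C[C@@H](O)[C@@H](C(=C)CO[Si](C)(C)C(C)(C)C)[C@H](O[Si](C)(C)C(C)(C)C)/C=C(C)\[C@@H]1O[Si](C)(C)C(C)(C)C | intermediate
37 | isovaleric acid (3-methylbutanoic acid) | CC(C)CC(=O)O | starting material
38 | C8 isovalerate of the cyclodecadiene (3R,6R,7R,8R) | C1/C=C(C)/C[C@@H](OC(=O)CC(C)C)[C@@H](C(=C)CO[Si](C)(C)C(C)(C)C)[C@H](O[Si](C)(C)C(C)(C)C)/C=C(C)\[C@@H]1O[Si](C)(C)C(C)(C)C | intermediate
39 | 1,10-epoxide, tris-TBS ether (1R,3R,6R,7R,8R,10R) | C=C(CO[Si](C)(C)C(C)(C)C)[C@H]1[C@H](O[Si](C)(C)C(C)(C)C)/C=C(/C)[C@H](O[Si](C)(C)C(C)(C)C)C[C@H]2O[C@]2(C)C[C@H]1OC(=O)CC(C)C | intermediate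
40 | epoxy triol (C3–OH, C6–OH, C12–OH; 1R,3R,6R,7S,8R,10R) | C=C(CO)[C@H]1[C@H](O)/C=C(/C)[C@H](O)C[C@H]2O[C@]2(C)C[C@H]1OC(=O)CC(C)C | intermediate
41 | C12 aldehyde of 40 | C=C(C=O)[C@H]1[C@H](O)/C=C(/C)[C@H](O)C[C@H]2O[C@]2(C)C[C@H]1OC(=O)CC(C)C | intermediate
42 | 6,12-lactol (C12 epimers) | C=C1C(O)O[C@@H]2/C=C(/C)[C@H](O)C[C@H]3O[C@]3(C)C[C@@H](OC(=O)CC(C)C)[C@@H]12 | intermediate
43 | CNP0300193.1, (1R,3R,6R,7R,8R,10R,4Z)-1,10-epoxy-3-hydroxy-8-(3-methylbutanoyloxy)germacra-4,11(13)-dien-12,6-olide | C=C1C(=O)O[C@@H]2/C=C(/C)[C@H](O)C[C@H]3O[C@]3(C)C[C@@H](OC(=O)CC(C)C)[C@@H]12 | target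

**Step count and risks**
Total: 26 steps. Longest linear sequence: 21 steps (steps 1–6, 11, 12, 14–26).

Steps most likely to fail:

1. Step 21 (Proposed new method). The β-PMB-oxy alkylzinc or the derived alkylpalladium may lose alkoxide by β-elimination, or chain-to-chain coupling may outrun closure of the strained ten-membered ring. Fallback, from 32 back to 35: C9–C10 would be closed by carbonyl addition instead of cross-coupling. Alcohol 32 would be oxidised (Dess–Martin periodinane, NaHCO3, CH2Cl2) to the C9 aldehyde F1. This would be cyclised by an intramolecular Nozaki–Hiyama–Kishi reaction (CrCl2, divalent chromium, with catalytic NiCl2, DMSO/THF, high dilution) to the ten-membered allylic alcohol F2 (C9 epimers). Acylation (ClCO2Me, pyridine) would give the allylic methyl carbonate F3, and palladium-catalysed formate hydrogenolysis (Pd(OAc)2, PBu3, HCO2NH4, THF), which delivers hydride to the more hindered allyl terminus C9 and keeps the C1=C10 alkene, would return macrocycle 35.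

2. Step 24. The peracid may be delivered to the wrong face, or to both faces, of C1=C10 if the ring conformer exposes the other side. Fallback, from 38 back to 39: the face would be inverted through a halohydrin. N-Bromosuccinimide in THF/H2O at 0 °C should form the bromonium ion on the accessible face and water should open it anti at the tertiary C10, giving the bromohydrin F4 (C1–Br, C10–OH). Base (DBU, toluene, 23 °C) would then close the oxirane with inversion at C1, placing oxygen on the face opposite to the one the peracid attacks.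

3. Step 25. The trisubstituted oxirane may be opened by fluoride, or by transannular attack, under the acidic conditions needed to remove three silyl ethers. Fallback, from 38 back to 43: the order of events would be changed so that the oxirane is made last. Ester 38 would be desilylated (HF·pyridine, pyridine, THF) to the diene triol F5, then lactonised (TEMPO, PhI(OAc)2) to the 1(10)E,4Z-dienolide F6. Epoxidation of F6 with m-CPBA (NaHCO3, CH2Cl2, 0 °C) at the only electron-rich alkene, C1=C10, would give 43 directly.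

**Further compounds**
F1 | step 21 | C9 aldehyde from 32 (C8 PMB ether, C10 E-alkenyl iodide) | O=C[C@@H](OCc1ccc(OC)cc1)[C@@H](C(=C)CO[Si](C)(C)C(C)(C)C)[C@H](O[Si](C)(C)C(C)(C)C)/C=C(C)\[C@H](O[Si](C)(C)C(C)(C)C)C/C=C(C)/I
F2 | step 21 | ten-membered allylic alcohol (C9–OH epimers; 1(10)E,4Z) | C1/C=C(C)/C(O)[C@@H](OCc2ccc(OC)cc2)[C@@H](C(=C)CO[Si](C)(C)C(C)(C)C)[C@H](O[Si](C)(C)C(C)(C)C)/C=C(C)\[C@@H]1O[Si](C)(C)C(C)(C)C
F3 | step 21 | C9 allylic methyl carbonate of F2 | C1/C=C(C)/C(OC(=O)OC)[C@@H](OCc2ccc(OC)cc2)[C@@H](C(=C)CO[Si](C)(C)C(C)(C)C)[C@H](O[Si](C)(C)C(C)(C)C)/C=C(C)\[C@@H]1O[Si](C)(C)C(C)(C)C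
F4 | step 24 | bromohydrin of 38 (C1–Br, C10–OH) | C=C(CO[Si](C)(C)C(C)(C)C)[C@H]1[C@H](O[Si](C)(C)C(C)(C)C)/C=C(/C)[C@H](O[Si](C)(C)C(C)(C)C)C[C@H](Br)[C@@](O)(C)C[C@H]1OC(=O)CC(C)C
F5 | step 25 | diene triol from 38 (C3–OH, C6–OH, C12–OH; C8 isovalerate) | C1/C=C(C)/C[C@@H](OC(=O)CC(C)C)[C@@H](C(=C)CO)[C@H](O)/C=C(C)\[C@@H]1O
F6 | step 25 | 1(10)E,4Z-dien-12,6-olide (target lacking the oxirane) | C=C1C(=O)O[C@@H]2/C=C(/C)[C@H](O)C/C=C(C)/C[C@@H](OC(=O)CC(C)C)[C@@H]12
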